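**Plan**

- Numbering: C1–C25 in the order of the target SMILES (C5 lactone CH–O, C7 lactone α-carbon, C8 alkylidene CH, C20 carbinol, C25 lactone carbonyl); ring A is the α-alkylidene-γ-butyrolactone, ring B the butenolide.
- Cuts: ring A at C25–O5 (lactonisation); C7–C25 and C8–C9 in one operation (alkyne C7≡C8, CO2 and a C9–zinc reagent); ring B from a 3-furyl group; C19–C20 (dithiane alkylation); C9–C10 (Wittig methylenation of SeO2-oxidised geranyl acetate).
- Forward: geranyl acetate is built up to the C9–C24 homoallylic zinc iodide (fragment B); the C1–C8 alkynol (fragment A) comes in one step from 3-methylbut-2-enal; the two are joined at C8–C9 while CO2 enters at C7; ring A then closes by lactonisation and ring B is made last from the furan.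
- Stereochemistry: C5 (S) from a chiral phosphoric acid-catalysed propargylation; C20 (R) from a CBS reduction; C7=C8 (Z) from syn addition across the alkyne; C11=C13 and C16=C18 (E) from geranyl acetate.
- Enabling feature: the C7=C8 olefin carries C25 and C9 on the same side, which is what syn addition of CO2 and a carbon group to a terminal alkyne C7≡C8 leaves behind. O5 sits homopropargylic to that alkyne, where as a metal alkoxide it can steer the carboxyl to C7.

Key step: step 15

Remark on the chemistry (assumption): a nickelacycle formed from an unassisted terminal alkyne and CO2 is taken to carry the carboxyl on the unsubstituted carbon. The C5 hydroxyl is therefore left unprotected and used as its alkoxide to direct CO2 to C7, and the hydroxy acid is isolated before ring A is closed.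

**Route**

Step 1
Reactants: 1 3-methylbut-2-enal
Product: 2 (4S)-6-methylhept-5-en-1-yn-4-ol
Conditions: allenylboronic acid pinacol ester, (S)-3,3'-bis(2,4,6-triisopropylphenyl)-1,1'-binaphthyl-2,2'-diyl hydrogen phosphate (5 mol%), 4 Å MS, toluene, 0 °C
Reagents that add atoms: allenylboronic acid pinacol ester, C=C=CB1OC(C)(C)C(C)(C)O1
Why: Chiral phosphoric acid-catalysed propargylation (SE2' allenylboration) of an enal runs through a closed six-membered transition state in which the catalyst hydrogen-bonds to a boronate oxygen and the formyl hydrogen, and the (S)-catalyst should direct the propargyl group to the Si face of the aldehyde and so set C5 as S.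

Step 2
Reactants: 3 geranyl acetate
Product: 4 (2E,6E)-8-hydroxy-3,7-dimethylocta-2,6-dien-1-yl acetate
Conditions: SeO2 (cat.), t-BuOOH, salicylic acid (cat.), CH2Cl2, rt
Reagents that add atoms: tert-butyl hydroperoxide, CC(C)(C)OO
Why: Catalytic Riley oxidation (ene reaction, then [2,3]-sigmatropic shift) picks the E-methyl group of the electron-richer terminal olefin, the other olefin being deactivated by the allylic acetate.

Step 3
Reactants: 4 (2E,6E)-8-hydroxy-3,7-dimethylocta-2,6-dien-1-yl acetate
Product: 5 (2E,6E)-3,7-dimethyl-8-oxoocta-2,6-dien-1-yl acetate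
Conditions: MnO2, CH2Cl2, rt
Reagents that add atoms: none
Why: MnO2 oxidises allylic alcohols selectively to enals and should leave the acetate and the E geometry untouched.

Step 4
Reactants: 5 (2E,6E)-3,7-dimethyl-8-oxoocta-2,6-dien-1-yl acetate
Product: 6 (2E,6E)-3,7-dimethylnona-2,6,8-trien-1-yl acetate
Conditions: Ph3PCH3Br, KN(SiMe3)2, THF, −78 to 0 °C
Reagents that add atoms: methyltriphenylphosphonium bromide, C[P+](c1ccccc1)(c1ccccc1)c1ccccc1.[Br-]
Why: Wittig methylenation of the unhindered enal at low temperature is much faster than attack of the ylide on the acetate and adds C9 to the former aldehyde carbon C10.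

Step 5
Reactants: 6 (2E,6E)-3,7-dimethylnona-2,6,8-trien-1-yl acetate
Product: 7 (2E,6E)-3,7-dimethylnona-2,6,8-trien-1-ol
Conditions: K2CO3 (cat.), MeOH, rt
Reagents that add atoms: none
Why: Base-catalysed transesterification with methanol removes the acetate without touching the triene.

Step 6
Reactants: 7 (2E,6E)-3,7-dimethylnona-2,6,8-trien-1-ol
Product: 8 (3E,7E)-9-bromo-3,7-dimethylnona-1,3,7-triene
Conditions: CBr4, PPh3, CH2Cl2, 0 °C
Reagents that add atoms: carbon tetrabromide, BrC(Br)(Br)Br
Why: Appel bromination of the primary allylic alcohol proceeds by SN2 displacement of the oxyphosphonium ion and should not transpose the allyl system.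

Step 7
Reactants: 9 furan-3-carbaldehyde
Product: 10 2-(furan-3-yl)-1,3-dithiane
Conditions: propane-1,3-dithiol, BF3·OEt2 (cat.), CH2Cl2, 0 °C
Reagents that add atoms: propane-1,3-dithiol, SCCCS
Why: Lewis acid-catalysed dithioacetalisation turns the aldehyde into an acyl anion precursor for Corey–Seebach umpolung, and the furan tolerates catalytic BF3·OEt2 at 0 °C.

Step 8
Reactants: 10 2-(furan-3-yl)-1,3-dithiane, 8 (3E,7E)-9-bromo-3,7-dimethylnona-1,3,7-triene
Product: 12 2-[(2E,6E)-3,7-dimethylnona-2,6,8-trien-1-yl]-2-(furan-3-yl)-1,3-dithiane, via lithio dithiane 11 (not isolated)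
Conditions: n-BuLi, THF, −78 to −30 °C; then 8, −78 to 0 °C
Reagents that add atoms: none
Why: Corey–Seebach alkylation, in which the aryl-stabilised dithianyllithium forms faster than ring lithiation of the furan and attacks the primary allylic bromide at its α-carbon (SN2), forming C19–C20 with the E olefin intact.

Step 9
Reactants: 12 2-[(2E,6E)-3,7-dimethylnona-2,6,8-trien-1-yl]-2-(furan-3-yl)-1,3-dithiane
Product: 13 (3E,7E)-1-(furan-3-yl)-4,8-dimethyldeca-3,7,9-trien-1-one
Conditions: MeI, CaCO3, MeCN/H2O, 40 °C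
Reagents that add atoms: water, O
Why: Alkylative dithiane hydrolysis (S-methylation, then hydrolysis of the sulfonium ion) under CaCO3 buffering unmasks the ketone without oxidants or heavy metals that would attack the furan or diene, at a pH that should not move the β,γ-olefin into conjugation.

Step 10
Reactants: 13 (3E,7E)-1-(furan-3-yl)-4,8-dimethyldeca-3,7,9-trien-1-one
Product: 14 (1R,3E,7E)-1-(furan-3-yl)-4,8-dimethyldeca-3,7,9-trien-1-ol
Conditions: (S)-1-methyl-3,3-diphenyltetrahydro-1H,3H-pyrrolo[1,2-c][1,3,2]oxazaborole (0.2 equiv), catecholborane, toluene, −78 °C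
Reagents that add atoms: none
Why: Corey–Bakshi–Shibata reduction, in which the ketone binds the oxazaborolidine boron with the larger 3-furyl group away from the catalyst and hydride is delivered to the face that gives the R carbinol (the sense the (S)-catalyst shows with aryl alkyl ketones), while catecholborane at −78 °C does not hydroborate the diene.

Step 11
Reactants: 14 (1R,3E,7E)-1-(furan-3-yl)-4,8-dimethyldeca-3,7,9-trien-1-ol
Product: 15 tert-butyl{[(1R,3E,7E)-1-(furan-3-yl)-4,8-dimethyldeca-3,7,9-trien-1-yl]oxy}dimethylsilane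
Conditions: TBSCl, imidazole, DMF, rt
Reagents that add atoms: tert-butyldimethylsilyl chloride, CC(C)(C)[Si](C)(C)Cl
Why: Standard silylation of the secondary alcohol gives an ether that should survive the organoborane, iodide, zinc and nickel steps.

Step 12
Reactants: 15 tert-butyl{[(1R,3E,7E)-1-(furan-3-yl)-4,8-dimethyldeca-3,7,9-trien-1-yl]oxy}dimethylsilane
Product: 17 (3E,7E,10R)-10-[(tert-butyldimethylsilyl)oxy]-10-(furan-3-yl)-3,7-dimethyldeca-3,7-dien-1-ol, via alkyl(disiamyl)borane 16 (not isolated)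
Conditions: disiamylborane (from BH3·THF and 2-methylbut-2-ene), THF, 0 °C; then NaOH, H2O2, 0 °C to rt
Reagents that add atoms: hydrogen peroxide, OO
Why: Brown hydroboration–oxidation with a hindered dialkylborane is selective for the monosubstituted terminus of the 1,3-diene over the trisubstituted olefins and the furan and gives the anti-Markovnikov homoallylic alcohol.

Step 13
Reactants: 17 (3E,7E,10R)-10-[(tert-butyldimethylsilyl)oxy]-10-(furan-3-yl)-3,7-dimethyldeca-3,7-dien-1-ol
Product: 18 tert-butyl{[(1R,3E,7E)-1-(furan-3-yl)-10-iodo-4,8-dimethyldeca-3,7-dien-1-yl]oxy}dimethylsilane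
Conditions: I2, PPh3, imidazole, CH2Cl2, 0 °C
Reagents that add atoms: iodine, II
Why: Appel-type iodination converts the primary alcohol into the iodide by SN2 under buffered conditions that spare the furan, the olefins and the silyl ether.

Step 14
Reactants: 18 tert-butyl{[(1R,3E,7E)-1-(furan-3-yl)-10-iodo-4,8-dimethyldeca-3,7-dien-1-yl]oxy}dimethylsilane
Product: 19 {(3E,7E,10R)-10-[(tert-butyldimethylsilyl)oxy]-10-(furan-3-yl)-3,7-dimethyldeca-3,7-dien-1-yl}zinc iodide (used as a titrated THF solution)
Conditions: Zn dust (activated with BrCH2CH2Br and Me3SiCl), LiCl, THF, 40 °C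
Reagents that add atoms: zinc, [Zn]
Why: LiCl-assisted direct insertion of zinc into a primary alkyl iodide gives an alkylzinc iodide that tolerates the silyl ether, the furan and the olefins and stays in the open homoallyl form.

Step 15
Reactants: 2 (4S)-6-methylhept-5-en-1-yn-4-ol, 20 carbon dioxide, 19 {(3E,7E,10R)-10-[(tert-butyldimethylsilyl)oxy]-10-(furan-3-yl)-3,7-dimethyldeca-3,7-dien-1-yl}zinc iodide
Product: 22 (2Z,6E,10E,13R)-13-[(tert-butyldimethylsilyl)oxy]-13-(furan-3-yl)-2-[(2S)-2-hydroxy-4-methylpent-3-en-1-yl]-6,10-dimethyltrideca-2,6,10-trienoic acid, via lithium alkoxide 21 (not isolated)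
Conditions: LiN(SiMe3)2 (1.0 equiv), THF, −78 °C; then 19 (2 equiv), Ni(cod)2 (0.3–1.0 equiv), CO2 (1 atm), THF/DMSO, 0 °C to rt; aq. HCl to pH 4 at 0 °C
Reagents that add atoms: none
Why: Proposed new method: the lithium alkoxide at O5 takes up the alkylzinc as an alkoxy(alkyl)zinc species next to the alkyne, zerovalent nickel binds C7≡C8, and CO2 bonds to C7 while nickel takes C8 in a five-membered oxanickelacycle (Ni–C8=C7–C25(=O)–O) whose carboxylate is held by the alkoxide-bound zinc; transmetalation of C9 from zinc to nickel and reductive elimination then form C8–C9 cis to the carboxylate, and the alternative order (alkyl transfer to C8 first, then CO2 insertion into the alkoxide-chelated C7–metal bond) would end in the same constitution and geometry. The closest known reaction types are the nickel-catalysed methylative carboxylation of homopropargylic alcohols with Me2Zn and CO2, which puts the carboxyl on the alkyne carbon nearer the hydroxyl with syn delivery of both groups, and the Ni(cod)2-mediated alkylative carboxylation of terminal alkynes with organozinc reagents; not yet shown are the terminal alkyne in the hydroxyl-directed mode and a primary alkylzinc iodide with β-hydrogens. No ring closes, because O5 remains a metal alkoxide until the cold quench to pH 4 and the hydroxy acid is carried on before it lactonises, and no stereocentre is formed, C5 and C20 passing through unchanged. The step needs regioselectivity (C25 on C7, not C8), secured by the free homopropargylic alkoxide, syn addition, which is inherent in the metallacycle and gives the Z olefin, and alkyl transfer in preference to β-hydride elimination of the homoallylic alkylnickel, favoured by phosphine-free nickel, low temperature and excess 19.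

Step 16
Reactants: 22 (2Z,6E,10E,13R)-13-[(tert-butyldimethylsilyl)oxy]-13-(furan-3-yl)-2-[(2S)-2-hydroxy-4-methylpent-3-en-1-yl]-6,10-dimethyltrideca-2,6,10-trienoic acid
Product: 23 (3Z,5S)-3-[(4E,8E,11R)-11-[(tert-butyldimethylsilyl)oxy]-11-(furan-3-yl)-4,8-dimethylundeca-4,8-dien-1-ylidene]-5-(2-methylprop-1-en-1-yl)oxolan-2-one
Conditions: EDC·HCl [N-(3-dimethylaminopropyl)-N'-ethylcarbodiimide hydrochloride], DMAP (cat.), CH2Cl2, 0 °C to rt
Reagents that add atoms: none
Why: Steglich-type carbodiimide activation of the acid and 5-exo-trig attack of the C5 hydroxyl on the acyl carbon close ring A with retention at C5 and without acid that could ionise the allylic C5–O bond.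

Step 17
Reactants: 23 (3Z,5S)-3-[(4E,8E,11R)-11-[(tert-butyldimethylsilyl)oxy]-11-(furan-3-yl)-4,8-dimethylundeca-4,8-dien-1-ylidene]-5-(2-methylprop-1-en-1-yl)oxolan-2-one
Product: 26 (3Z,5S)-3-[(4E,8E,11R)-11-[(tert-butyldimethylsilyl)oxy]-4,8-dimethyl-11-(5-oxo-2,5-dihydrofuran-3-yl)undeca-4,8-dien-1-ylidene]-5-(2-methylprop-1-en-1-yl)oxolan-2-one, via furan endoperoxide 24 (not isolated), via hydroxybutenolide 25 (not isolated)
Conditions: O2, hν, 5,10,15,20-tetraphenylporphyrin (cat.), i-Pr2NEt, CH2Cl2, −78 °C; then NaBH4, THF/EtOH, 0 °C; aq. HCl to pH 3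
Reagents that add atoms: dioxygen, O=O
Why: [4+2] cycloaddition of singlet oxygen to the furan should be much faster at −78 °C than its ene reaction with trisubstituted olefins, the hindered base then removes the endoperoxide bridgehead hydrogen on C23 remote from the C20 substituent (Kornblum–DeLaMare fragmentation) so that C23 becomes the carbonyl and C24 the lactol carbon, and borohydride reduction of the ring-opened aldehyde form followed by acidification relactonises to ring B.

Step 18
Reactants: 26 (3Z,5S)-3-[(4E,8E,11R)-11-[(tert-butyldimethylsilyl)oxy]-4,8-dimethyl-11-(5-oxo-2,5-dihydrofuran-3-yl)undeca-4,8-dien-1-ylidene]-5-(2-methylprop-1-en-1-yl)oxolan-2-one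
Product: 27 (3Z,5S)-3-[(4E,8E,11R)-11-hydroxy-4,8-dimethyl-11-(5-oxo-2,5-dihydrofuran-3-yl)undeca-4,8-dien-1-ylidene]-5-(2-methylprop-1-en-1-yl)oxolan-2-one
Conditions: HF·pyridine, pyridine, THF, 0 °C to rt
Reagents that add atoms: none
Why: Buffered fluoride desilylation cleaves the secondary silyl ether without opening either lactone or isomerising the butenolide.

**Compound list**

1 | 3-methylbut-2-enal | CC(C)=CC=O | starting material
2 | (4S)-6-methylhept-5-en-1-yn-4-ol | CC(C)=C[C@@H](O)CC#C | intermediate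
3 | geranyl acetate | CC(C)=CCC/C(C)=C/COC(C)=O | starting material
4 | (2E,6E)-8-hydroxy-3,7-dimethylocta-2,6-dien-1-yl acetate | OC/C(C)=C/CC/C(C)=C/COC(C)=O | intermediate
5 | (2E,6E)-3,7-dimethyl-8-oxoocta-2,6-dien-1-yl acetate | O=C/C(C)=C/CC/C(C)=C/COC(C)=O | intermediate
6 | (2E,6E)-3,7-dimethylnona-2,6,8-trien-1-yl acetate | C=C/C(C)=C/CC/C(C)=C/COC(C)=O | intermediate
7 | (2E,6E)-3,7-dimethylnona-2,6,8-trien-1-ol | C=C/C(C)=C/CC/C(C)=C/CO | intermediate
8 | (3E,7E)-9-bromo-3,7-dimethylnona-1,3,7-triene | C=C/C(C)=C/CC/C(C)=C/CBr | intermediate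
9 | furan-3-carbaldehyde | O=Cc1ccoc1 | starting material
10 | 2-(furan-3-yl)-1,3-dithiane | C1CSC(SC1)c1ccoc1 | intermediate
11 | 2-lithio-2-(furan-3-yl)-1,3-dithiane | [Li]C1(SCCCS1)c1ccoc1 | intermediate
12 | 2-[(2E,6E)-3,7-dimethylnona-2,6,8-trien-1-yl]-2-(furan-3-yl)-1,3-dithiane | C=C/C(C)=C/CC/C(C)=C/CC1(SCCCS1)c1ccoc1 | intermediate
13 | (3E,7E)-1-(furan-3-yl)-4,8-dimethyldeca-3,7,9-trien-1-one | C=C/C(C)=C/CC/C(C)=C/CC(=O)c1ccoc1 | intermediate
14 | (1R,3E,7E)-1-(furan-3-yl)-4,8-dimethyldeca-3,7,9-trien-1-ol | C=C/C(C)=C/CC/C(C)=C/C[C@@H](O)c1ccoc1 | intermediate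
15 | tert-butyl{[(1R,3E,7E)-1-(furan-3-yl)-4,8-dimethyldeca-3,7,9-trien-1-yl]oxy}dimethylsilane | C=C/C(C)=C/CC/C(C)=C/C[C@@H](O[Si](C)(C)C(C)(C)C)c1ccoc1 | intermediate
16 | {(3E,7E,10R)-10-[(tert-butyldimethylsilyl)oxy]-10-(furan-3-yl)-3,7-dimethyldeca-3,7-dien-1-yl}bis(3-methylbutan-2-yl)borane | CC(C)C(C)B(CC/C(C)=C/CC/C(C)=C/C[C@@H](O[Si](C)(C)C(C)(C)C)c1ccoc1)C(C)C(C)C | intermediate
17 | (3E,7E,10R)-10-[(tert-butyldimethylsilyl)oxy]-10-(furan-3-yl)-3,7-dimethyldeca-3,7-dien-1-ol | OCC/C(C)=C/CC/C(C)=C/C[C@@H](O[Si](C)(C)C(C)(C)C)c1ccoc1 | intermediate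
18 | tert-butyl{[(1R,3E,7E)-1-(furan-3-yl)-10-iodo-4,8-dimethyldeca-3,7-dien-1-yl]oxy}dimethylsilane | ICC/C(C)=C/CC/C(C)=C/C[C@@H](O[Si](C)(C)C(C)(C)C)c1ccoc1 | intermediate
19 | {(3E,7E,10R)-10-[(tert-butyldimethylsilyl)oxy]-10-(furan-3-yl)-3,7-dimethyldeca-3,7-dien-1-yl}zinc iodide | I[Zn]CC/C(C)=C/CC/C(C)=C/C[C@@H](O[Si](C)(C)C(C)(C)C)c1ccoc1 | intermediate
20 | carbon dioxide | O=C=O | starting material
21 | lithium (4S)-6-methylhept-5-en-1-yn-4-olate | CC(C)=C[C@@H](O[Li])CC#C | intermediate
22 | (2Z,6E,10E,13R)-13-[(tert-butyldimethylsilyl)oxy]-13-(furan-3-yl)-2-[(2S)-2-hydroxy-4-methylpent-3-en-1-yl]-6,10-dimethyltrideca-2,6,10-trienoic acid | CC(C)=C[C@@H](O)C/C(C(=O)O)=C/CC/C(C)=C/CC/C(C)=C/C[C@@H](O[Si](C)(C)C(C)(C)C)c1ccoc1 | intermediate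
23 | (3Z,5S)-3-[(4E,8E,11R)-11-[(tert-butyldimethylsilyl)oxy]-11-(furan-3-yl)-4,8-dimethylundeca-4,8-dien-1-ylidene]-5-(2-methylprop-1-en-1-yl)oxolan-2-one | CC(C)=C[C@@H]1C/C(=C/CC/C(C)=C/CC/C(C)=C/C[C@@H](O[Si](C)(C)C(C)(C)C)c2ccoc2)C(=O)O1 | intermediate
24 | 2,5-endoperoxide of the furan of 23 [2,3,7-trioxabicyclo[2.2.1]hept-5-en-5-yl in place of furan-3-yl; bridgehead configuration undefined] | CC(C)=C[C@@H]1C/C(=C/CC/C(C)=C/CC/C(C)=C/C[C@@H](O[Si](C)(C)C(C)(C)C)C2=CC3OOC2O3)C(=O)O1 | intermediate
25 | hydroxybutenolide [2-hydroxy-5-oxo-2,5-dihydrofuran-3-yl in place of the furan-3-yl of 23; both lactol epimers] | CC(C)=C[C@@H]1C/C(=C/CC/C(C)=C/CC/C(C)=C/C[C@@H](O[Si](C)(C)C(C)(C)C)C2=CC(=O)OC2O)C(=O)O1 | intermediate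
26 | (3Z,5S)-3-[(4E,8E,11R)-11-[(tert-butyldimethylsilyl)oxy]-4,8-dimethyl-11-(5-oxo-2,5-dihydrofuran-3-yl)undeca-4,8-dien-1-ylidene]-5-(2-methylprop-1-en-1-yl)oxolan-2-one | CC(C)=C[C@@H]1C/C(=C/CC/C(C)=C/CC/C(C)=C/C[C@@H](O[Si](C)(C)C(C)(C)C)C2=CC(=O)OC2)C(=O)O1 | intermediate
27 | (3Z,5S)-3-[(4E,8E,11R)-11-hydroxy-4,8-dimethyl-11-(5-oxo-2,5-dihydrofuran-3-yl)undeca-4,8-dien-1-ylidene]-5-(2-methylprop-1-en-1-yl)oxolan-2-one (CNP0358093.3) | CC(C)=C[C@@H]1C/C(=C/CC/C(C)=C/CC/C(C)=C/C[C@@H](O)C2=CC(=O)OC2)C(=O)O1 | target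

**Step count and risks**

Total steps: 18. Longest linear sequence: 16 steps (3 to 27 through steps 2–6 and 8–18).

The three steps most likely to fail:

Step 15 (proposed new method). What may go wrong: β-hydride elimination at the alkylnickel stage, so that hydrogen and not the chain is delivered to C8; carboxylation at the unsubstituted alkyne carbon if the alkoxide fails to direct; nickel-induced oligomerisation of the terminal alkyne. The fallback uses known chemistry, sets out from 2 and 18 and returns to the route at 23. The dilithio derivative of 2 (n-BuLi, 2 equiv, THF/DMPU, −78 to 0 °C) is alkylated at the acetylide carbon with 18 to give the internal alkynol (4S,10E,14E,17R)-17-[(tert-butyldimethylsilyl)oxy]-17-(furan-3-yl)-2,10,14-trimethylheptadeca-2,10,14-trien-6-yn-4-ol F1. Hydroxyl-directed trans-hydrostannation ([Cp*RuCl]4 cat., Bu3SnH, CH2Cl2, rt) delivers tin to C7 and hydrogen to C8 from opposite faces and gives the (6Z)-6-(tributylstannyl)alkenol F2. Iododestannylation (I2, CH2Cl2, 0 °C) with retention gives the (6Z)-6-iodoalkenol F3. Carbonylative lactonisation (Pd(PPh3)4 cat., CO 1 atm, Et3N, MeCN, 50 °C) then closes ring A and gives 23 with C9 cis to C25. Here C8–C9 arises by SN2 alkylation and C7–C25 by CO insertion, so neither nickel nor zinc reagent 19 is needed.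

Step 17. What may go wrong: ene-type oxidation of the three trisubstituted olefins in competition with the furan cycloaddition, fragmentation of the endoperoxide toward the wrong carbonyl position, or conjugate reduction of the alkylidene lactone by borohydride. The fallback sets out from 23 and returns at 26. Iridium-catalysed C–H borylation ([Ir(OMe)(cod)]2, 4,4'-di-tert-butyl-2,2'-bipyridine, B2pin2, hexane/THF, rt) at the only unhindered furan α-position, C23, gives the C23 pinacol boronate of 23 F4. Oxidation of the C–B bond (NaBO3·4H2O, THF/H2O, 0 °C) gives the C23 furanol F5, which tautomerises (Et3N, CH2Cl2) to the conjugated butenolide 26. Neither singlet oxygen nor a hydride reagent is used.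

Step 9. What may go wrong: migration of the C16=C18 double bond into conjugation with the new C20 ketone during unmasking, or incomplete cleavage of the 2-aryl dithiane under conditions mild enough for the furan and the diene. The fallback sets out from 7 and returns at 13. Corey–Kim chlorination (NCS, Me2S, CH2Cl2, −20 to 0 °C) gives (3E,7E)-9-chloro-3,7-dimethylnona-1,3,7-triene F6. A carbonylative Stille coupling with tributyl(furan-3-yl)stannane (PdCl2(PPh3)2 cat., CO 3 atm, THF, 50 °C) joins the allyl terminus, CO and the furan directly to ketone 13 under neutral conditions, so that steps 6 to 9 and the dithiane are bypassed.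

Further compounds
F1 | step 15 | (4S,10E,14E,17R)-17-[(tert-butyldimethylsilyl)oxy]-17-(furan-3-yl)-2,10,14-trimethylheptadeca-2,10,14-trien-6-yn-4-ol | CC(C)=C[C@@H](O)CC#CCC/C(C)=C/CC/C(C)=C/C[C@@H](O[Si](C)(C)C(C)(C)C)c1ccoc1
F2 | step 15 | (4S,6Z,10E,14E,17R)-17-[(tert-butyldimethylsilyl)oxy]-17-(furan-3-yl)-2,10,14-trimethyl-6-(tributylstannyl)heptadeca-2,6,10,14-tetraen-4-ol | CC(C)=C[C@@H](O)C/C(=C/CC/C(C)=C/CC/C(C)=C/C[C@@H](O[Si](C)(C)C(C)(C)C)c1ccoc1)[Sn](CCCC)(CCCC)CCCC
F3 | step 15 | (4S,6Z,10E,14E,17R)-17-[(tert-butyldimethylsilyl)oxy]-17-(furan-3-yl)-6-iodo-2,10,14-trimethylheptadeca-2,6,10,14-tetraen-4-ol | CC(C)=C[C@@H](O)C/C(I)=C/CC/C(C)=C/CC/C(C)=C/C[C@@H](O[Si](C)(C)C(C)(C)C)c1ccoc1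
F4 | step 17 | (3Z,5S)-3-{(4E,8E,11R)-11-[(tert-butyldimethylsilyl)oxy]-4,8-dimethyl-11-[5-(4,4,5,5-tetramethyl-1,3,2-dioxaborolan-2-yl)furan-3-yl]undeca-4,8-dien-1-ylidene}-5-(2-methylprop-1-en-1-yl)oxolan-2-one | CC(C)=C[C@@H]1C/C(=C/CC/C(C)=C/CC/C(C)=C/C[C@@H](O[Si](C)(C)C(C)(C)C)c2cc(B3OC(C)(C)C(C)(C)O3)oc2)C(=O)O1
F5 | step 17 | (3Z,5S)-3-[(4E,8E,11R)-11-[(tert-butyldimethylsilyl)oxy]-11-(5-hydroxyfuran-3-yl)-4,8-dimethylundeca-4,8-dien-1-ylidene]-5-(2-methylprop-1-en-1-yl)oxolan-2-one | CC(C)=C[C@@H]1C/C(=C/CC/C(C)=C/CC/C(C)=C/C[C@@H](O[Si](C)(C)C(C)(C)C)c2cc(O)oc2)C(=O)O1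
F6 | step 9 | (3E,7E)-9-chloro-3,7-dimethylnona-1,3,7-triene | C=C/C(C)=C/CC/C(C)=C/CCl
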